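The route rests on cutting the pyran ring of the 1H-isochromen-8-one core at C4–C4a. The key step exploits that ring as a doubly vinylogous ester (O2–C3=C4–C4a=C8a–C8=O) whose C1–O2 bond is allylic to C8a=C4a: an allyl vinyl ether made in the flask from a 2-(hydroxymethyl)-3-(phenylthio)cyclohexenone and an enone ketal undergoes a [3,3] shift that forms C4–C4a, expels thiophenol and recloses by oxa-6π-electrocyclization, giving the complete bicyclic trienone in one operation. The precursor is a monocyclic enone carrying both stereocenters, set by osmylation of a carvone-derived acetate whose own centre is later erased.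

Key step: step 11

Remark: compounds 1, 5, 16 and 17 are taken to be commercial; ArCO stands for 2-methoxy-3,4-bis(methoxymethoxy)-6-methylbenzoyl; bicyclic compounds carry isochromene numbering (C1, O2, C3, C4, C4a, C5–C8, C8a).

Step 1
Reactants: 1 (R)-(−)-carvone
Product: 3 (R)-5-acetoxy-2-methylcyclohex-2-en-1-one, via methoxy hydroperoxide 2 (not isolated)
Conditions: O3, CH2Cl2/MeOH, −78 °C; then Ac2O, Et3N, DMAP (cat.), −78 → 23 °C
Reagents that add atoms: ozone, O=[O+][O-]; methanol, CO
Why: The electron-rich isopropenyl group should be ozonised in preference to the deactivated enone alkene, and the peracetate of the resulting α-methoxy hydroperoxide 2 should undergo Criegee rearrangement with migration of the ring carbon and retention at C5.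

Step 2
Reactants: 3 (R)-5-acetoxy-2-methylcyclohex-2-en-1-one
Product: 4 (1R,3R,4R)-3,4-dihydroxy-4-methyl-5-oxocyclohexyl acetate
Conditions: OsO4 (2 mol%), NMO, citric acid, tBuOH/H2O, 23 °C
Reagents that add atoms: osmium tetroxide, O=[Os](=O)(=O)=O; N-methylmorpholine N-oxide, C[N+]1([O-])CCOCC1; water, O
Why: Upjohn syn-dihydroxylation should give the cis-diol with OsO4 adding to the enone face anti to the pseudo-axial C5 acetoxy group, which sets both carbinol centres as R; the minor diastereomer is to be removed here by chromatography, because it would become the enantiomer once C5 is erased in step 7.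

Step 3
Reactants: 5 2,3,4-trimethoxy-6-methylbenzaldehyde
Product: 6 2,3,4-trihydroxy-6-methylbenzaldehyde
Conditions: BBr3, CH2Cl2, −78 → 23 °C; H2O
Reagents that add atoms: none
Why: Lewis-acid cleavage of aryl methyl ethers with BBr3 should remove all three methyl groups without touching the aldehyde or the ring methyl.

Step 4
Reactants: 6 2,3,4-trihydroxy-6-methylbenzaldehyde
Product: 7 2-hydroxy-3,4-bis(methoxymethoxy)-6-methylbenzaldehyde
Conditions: MOMCl (2.1 equiv), iPr2NEt, CH2Cl2, 0 °C
Reagents that add atoms: chloromethyl methyl ether, COCCl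
Why: Williamson-type O-alkylation should take the 4- and 3-hydroxyls, since the 2-hydroxyl is hydrogen-bonded to the aldehyde and is the least nucleophilic.

Step 5
Reactants: 7 2-hydroxy-3,4-bis(methoxymethoxy)-6-methylbenzaldehyde
Product: 8 2-methoxy-3,4-bis(methoxymethoxy)-6-methylbenzaldehyde
Conditions: MeI, K2CO3, DMF, 23 °C
Reagents that add atoms: iodomethane, CI
Why: Williamson methylation of the one remaining phenol should proceed once the chelated hydroxyl is deprotonated in DMF.

Step 6
Reactants: 8 2-methoxy-3,4-bis(methoxymethoxy)-6-methylbenzaldehyde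
Product: 9 2-methoxy-3,4-bis(methoxymethoxy)-6-methylbenzoic acid
Conditions: NaClO2, NaH2PO4, 2-methylbut-2-ene, tBuOH/H2O, 23 °C
Reagents that add atoms: sodium chlorite, [Na+].[O-]Cl=O
Why: Pinnick oxidation at buffered pH should convert the hindered aldehyde to the acid while the alkene scavenger protects the electron-rich ring and the MOM ethers survive.

Step 7
Reactants: 9 2-methoxy-3,4-bis(methoxymethoxy)-6-methylbenzoic acid; 4 (1R,3R,4R)-3,4-dihydroxy-4-methyl-5-oxocyclohexyl acetate
Product: 12 (1R,6R)-6-hydroxy-6-methyl-5-oxocyclohex-3-en-1-yl 2-methoxy-3,4-bis(methoxymethoxy)-6-methylbenzoate, via acid chloride 10 (not isolated), via acetoxy ester 11 (not isolated)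
Conditions: 9, 1-chloro-N,N,2-trimethylprop-1-en-1-amine, CH2Cl2, 0 → 23 °C; then 4, DMAP, Et3N, 23 → 40 °C; then DBU, 0 °C
Reagents that add atoms: none
Why: Neutral chloroenamine activation should spare the MOM ethers, DMAP-catalysed acylation should take the secondary hydroxyl over the tertiary one with retention at both carbinol centres, and DBU should then expel acetate from the β-acetoxy ketone by E1cB elimination, giving the enone and erasing the relay centre.

Step 8
Reactants: 12 (1R,6R)-6-hydroxy-6-methyl-5-oxocyclohex-3-en-1-yl ester of ArCO2H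
Product: 13 (1R,6R)-6-hydroxy-4-(hydroxymethyl)-6-methyl-5-oxocyclohex-3-en-1-yl 2-methoxy-3,4-bis(methoxymethoxy)-6-methylbenzoate
Conditions: 37% aq. CH2O, DMAP (0.3 equiv), THF/H2O, 23 °C
Reagents that add atoms: formaldehyde, C=O
Why: The Morita–Baylis–Hillman reaction of cyclohexenones with aqueous formaldehyde under DMAP catalysis should place the hydroxymethyl group (the future C1) on the enone α-carbon, the only position that can react.

Step 9
Reactants: 13 (1R,6R)-6-hydroxy-4-(hydroxymethyl)-6-methyl-5-oxocyclohex-3-en-1-yl ester of ArCO2H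
Product: 15 (1R,6R)-6-hydroxy-4-(hydroxymethyl)-6-methyl-5-oxo-3-(phenylsulfanyl)cyclohex-3-en-1-yl 2-methoxy-3,4-bis(methoxymethoxy)-6-methylbenzoate, via thiol adduct 14 (not isolated)
Conditions: PhSH (1.0 equiv), Et3N (cat.), CH2Cl2, 0 °C; then NCS, pyridine, 0 → 23 °C
Reagents that add atoms: thiophenol, Sc1ccccc1
Why: Thia-Michael addition to the enone followed by NCS oxidation of the β-keto sulfide (Pummerer-type chlorination at the sulfur-bearing carbon, then loss of HCl through the acidic α-hydrogen) should give the β-(phenylthio)enone, installing the leaving group on the future C4a; the sp3 centres of 14 are lost again.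

Step 10
Reactants: 16 methyl 2,2-dimethoxypropanoate; 17 tert-butyl (triphenylphosphoranylidene)acetate
Product: 19 tert-butyl (2E)-4,4-dimethoxypent-2-enoate, via 2,2-dimethoxypropanal 18 (not isolated)
Conditions: iBu2AlH, CH2Cl2, −78 °C; then 17, −78 → 23 °C
Reagents that add atoms: none
Why: The chelated aluminium hemiacetal should stop the reduction at the aldehyde stage, and Wittig olefination with the stabilised ylide on warming should give the E-enoate.

Step 11
Reactants: 15 (1R,6R)-6-hydroxy-4-(hydroxymethyl)-6-methyl-5-oxo-3-(phenylsulfanyl)cyclohex-3-en-1-yl ester of ArCO2H; 19 tert-butyl (2E)-4,4-dimethoxypent-2-enoate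
Product: 24 tert-butyl (2E)-3-[(6R,7R)-7-hydroxy-6-(ArCO2)-7-methyl-8-oxo-5,6,7,8-tetrahydro-1H-isochromen-3-yl]prop-2-enoate, via mixed ketal 20 (not isolated), via allyl vinyl ether 21 (not isolated), via Claisen ketone 22 (not isolated), via oxatriene 23 (not isolated)
Conditions: 19 (4 equiv), 2,4-dinitrophenol (10 mol%), PhMe, 110 °C, MeOH removed (4 Å MS); then Et3N, 23 °C
Reagents that add atoms: none
Why: Acid-catalysed ketal exchange at the primary allylic hydroxyl and loss of methanol (possible only toward the CH3 group) should give allyl vinyl ether 21, whose thermal [3,3]-sigmatropic shift through a chair transition state joins the nucleophilic enol ether terminus C4 to the electrophilic β-carbon C4a of the vinylogous thioester to give 22; E1cB loss of thiophenol through the only acidic α-position (C4) gives 1-oxatriene 23, and disrotatory 6π-oxa-electrocyclization re-forms O2–C1 to give 24. The closest known reaction types are the ketal Claisen rearrangement of allylic alcohols with enone ketals and the oxatriene-to-2H-pyran closure that ends Knoevenagel/electrocyclization routes to fused pyrans. The six-membered pyran ring is closed in the net sense by the single new σ bond C4–C4a in a pericyclic mode, since O2–C1, present in 21, is cut in the [3,3] event and re-made in the electrocyclization. No stereocenter is created in the product: the transient quaternary C4a of 22 becomes sp2, and C6 and C7 are remote from every bond change. The step needs primary-over-tertiary hydroxyl selectivity in the ketal exchange (sterics), [3,3] shift rather than ionisation of C1–O2 (weak acid, non-polar solvent, polarity-matched termini), and closure of the Z-oxatriene, which should be secured because thiophenol and Et3N equilibrate the C4=C4a geometry by reversible conjugate addition while the doubly vinylogous ester 24 is the thermodynamic sink.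

Step 12
Reactants: 24 tert-butyl (2E)-3-[(6R,7R)-7-hydroxy-6-(ArCO2)-7-methyl-8-oxo-5,6,7,8-tetrahydro-1H-isochromen-3-yl]prop-2-enoate
Product: 25 (2E)-3-[(6R,7R)-6-[(3,4-dihydroxy-2-methoxy-6-methylbenzoyl)oxy]-7-hydroxy-7-methyl-8-oxo-5,6,7,8-tetrahydro-1H-isochromen-3-yl]prop-2-enoic acid
Conditions: TFA/CH2Cl2 (1:4), 0 → 23 °C
Reagents that add atoms: none
Why: Acidolysis should cleave both aryl MOM ethers and the tert-butyl ester in one operation, while the push–pull dienyl ether, the hindered aryl ester and the tertiary α-ketol should tolerate anhydrous acid.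

Compound list
1 | (R)-(−)-carvone, (5R)-2-methyl-5-(prop-1-en-2-yl)cyclohex-2-en-1-one | CC1=CC[C@H](CC1=O)C(C)=C | starting material
2 | (5R)-5-(1-hydroperoxy-1-methoxyethyl)-2-methylcyclohex-2-en-1-one (side-chain centre unassigned) | CC1=CC[C@H](CC1=O)C(C)(OC)OO | intermediate
3 | (R)-5-acetoxy-2-methylcyclohex-2-en-1-one, (1R)-4-methyl-5-oxocyclohex-3-en-1-yl acetate | CC1=CC[C@H](CC1=O)OC(C)=O | intermediate
4 | (1R,3R,4R)-3,4-dihydroxy-4-methyl-5-oxocyclohexyl acetate | O[C@@H]1C[C@@H](OC(C)=O)CC(=O)[C@]1(C)O | intermediate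
5 | 2,3,4-trimethoxy-6-methylbenzaldehyde | COc1cc(C)c(C=O)c(OC)c1OC | starting material
6 | 2,3,4-trihydroxy-6-methylbenzaldehyde | Cc1cc(O)c(O)c(O)c1C=O | intermediate
7 | 2-hydroxy-3,4-bis(methoxymethoxy)-6-methylbenzaldehyde | COCOc1cc(C)c(C=O)c(O)c1OCOC | intermediate
8 | 2-methoxy-3,4-bis(methoxymethoxy)-6-methylbenzaldehyde | COCOc1cc(C)c(C=O)c(OC)c1OCOC | intermediate
9 | 2-methoxy-3,4-bis(methoxymethoxy)-6-methylbenzoic acid | COc1c(OCOC)c(OCOC)cc(C)c1C(=O)O | intermediate
10 | 2-methoxy-3,4-bis(methoxymethoxy)-6-methylbenzoyl chloride | COc1c(OCOC)c(OCOC)cc(C)c1C(Cl)=O | intermediate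
11 | (1R,2R,5R)-5-acetoxy-2-hydroxy-2-methyl-3-oxocyclohexyl 2-methoxy-3,4-bis(methoxymethoxy)-6-methylbenzoate | COc1c(OCOC)c(OCOC)cc(C)c1C(=O)O[C@@H]1C[C@@H](OC(C)=O)CC(=O)[C@]1(C)O | intermediate
12 | (1R,6R)-6-hydroxy-6-methyl-5-oxocyclohex-3-en-1-yl 2-methoxy-3,4-bis(methoxymethoxy)-6-methylbenzoate | COc1c(OCOC)c(OCOC)cc(C)c1C(=O)O[C@@H]1CC=CC(=O)[C@]1(C)O | intermediate
13 | (1R,6R)-6-hydroxy-4-(hydroxymethyl)-6-methyl-5-oxocyclohex-3-en-1-yl 2-methoxy-3,4-bis(methoxymethoxy)-6-methylbenzoate | COc1c(OCOC)c(OCOC)cc(C)c1C(=O)O[C@@H]1CC=C(CO)C(=O)[C@]1(C)O | intermediate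
14 | (1R,2R)-2-hydroxy-4-(hydroxymethyl)-2-methyl-3-oxo-5-(phenylsulfanyl)cyclohexyl 2-methoxy-3,4-bis(methoxymethoxy)-6-methylbenzoate (C4/C5 epimers) | COc1c(OCOC)c(OCOC)cc(C)c1C(=O)O[C@@H]1CC(Sc2ccccc2)C(CO)C(=O)[C@]1(C)O | intermediate
15 | (1R,6R)-6-hydroxy-4-(hydroxymethyl)-6-methyl-5-oxo-3-(phenylsulfanyl)cyclohex-3-en-1-yl 2-methoxy-3,4-bis(methoxymethoxy)-6-methylbenzoate | COc1c(OCOC)c(OCOC)cc(C)c1C(=O)O[C@@H]1CC(Sc2ccccc2)=C(CO)C(=O)[C@]1(C)O | intermediate
16 | methyl 2,2-dimethoxypropanoate | COC(=O)C(C)(OC)OC | starting material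
17 | tert-butyl (triphenylphosphoranylidene)acetate | CC(C)(C)OC(=O)C=P(c1ccccc1)(c1ccccc1)c1ccccc1 | starting material
18 | 2,2-dimethoxypropanal | COC(C)(OC)C=O | intermediate
19 | tert-butyl (2E)-4,4-dimethoxypent-2-enoate | COC(C)(OC)/C=C/C(=O)OC(C)(C)C | intermediate
20 | mixed methyl ketal of 19 on the primary hydroxyl of 15 (ketal carbon epimers) | COc1c(OCOC)c(OCOC)cc(C)c1C(=O)O[C@@H]1CC(Sc2ccccc2)=C(COC(C)(OC)/C=C/C(=O)OC(C)(C)C)C(=O)[C@]1(C)O | intermediate
21 | allyl vinyl ether: tert-butyl (2E)-4-alkoxypenta-2,4-dienoate in which the alkoxy group is the C4 oxymethyl of 15 | COc1c(OCOC)c(OCOC)cc(C)c1C(=O)O[C@@H]1CC(Sc2ccccc2)=C(COC(=C)/C=C/C(=O)OC(C)(C)C)C(=O)[C@]1(C)O | intermediate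
22 | Claisen ketone: tert-butyl (2E)-5-[(4R,5R)-5-(ArCO2)-4-hydroxy-4-methyl-2-methylidene-3-oxo-1-(phenylsulfanyl)cyclohexyl]-4-oxopent-2-enoate (C1 epimers) | COc1c(OCOC)c(OCOC)cc(C)c1C(=O)O[C@@H]1CC(Sc2ccccc2)(CC(=O)/C=C/C(=O)OC(C)(C)C)C(=C)C(=O)[C@]1(C)O | intermediate
23 | 1-oxatriene: tert-butyl (2E,5Z)-5-[(4R,5R)-5-(ArCO2)-4-hydroxy-4-methyl-2-methylidene-3-oxocyclohexylidene]-4-oxopent-2-enoate | COc1c(OCOC)c(OCOC)cc(C)c1C(=O)O[C@@H]1C/C(=C/C(=O)/C=C/C(=O)OC(C)(C)C)C(=C)C(=O)[C@]1(C)O | intermediate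
24 | tert-butyl (2E)-3-[(6R,7R)-7-hydroxy-6-{[2-methoxy-3,4-bis(methoxymethoxy)-6-methylbenzoyl]oxy}-7-methyl-8-oxo-5,6,7,8-tetrahydro-1H-isochromen-3-yl]prop-2-enoate | COc1c(OCOC)c(OCOC)cc(C)c1C(=O)O[C@@H]1CC2=C(COC(/C=C/C(=O)OC(C)(C)C)=C2)C(=O)[C@]1(C)O | intermediate
25 | (2E)-3-[(6R,7R)-6-[(3,4-dihydroxy-2-methoxy-6-methylbenzoyl)oxy]-7-hydroxy-7-methyl-8-oxo-5,6,7,8-tetrahydro-1H-isochromen-3-yl]prop-2-enoic acid | COc1c(O)c(O)cc(C)c1C(=O)O[C@@H]1CC2=C(COC(/C=C/C(=O)O)=C2)C(=O)[C@]1(C)O | target

Total step count: 12.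
Longest linear sequence: 9 steps (5 to 25 through steps 3, 4, 5, 6, 7, 8, 9, 11 and 12).

Steps most likely to fail

Step 11. The allyl vinyl ether may ionise at C1–O2 instead of rearranging, or liberated thiophenol may intercept the oxatriene, so that the cascade stalls before ring closure. The fallback sets out from 15. Oxidation with mCPBA (2.1 equiv, CH2Cl2, 0 °C) should give the vinyl sulfone F1. Ketal exchange with 19 (PPTS, 5 Å MS, PhH, 50 °C) should give the mixed ketal F2. Warming with 2,4-dinitrophenol in PhMe (90–110 °C) should generate the enol ether F3. In F3, C4 should attack the β-sulfonyl enone carbon C4a in a polar 6-endo addition–elimination that expels non-nucleophilic benzenesulfinate; the electron-poor allyl part should no longer ionise. The fallback comes back to the route at 24.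

Step 2. Facial selectivity of the osmylation may be poor, which after step 7 would show up as loss of enantiomeric purity. The fallback sets out from 3. Methanolysis (K2CO3, MeOH, 0 °C) should give (R)-5-hydroxy-2-methylcyclohex-2-en-1-one F4, and TBSCl/imidazole its silyl ether F5. The bulkier pseudo-axial C5 group of F5 should shield one enone face more strongly, and OsO4/NMO should then give the diol F6. Acylation with 10 as in step 7 should give the silyloxy ester F7, and DBU-mediated β-elimination of the silyloxy group brings the fallback back to the route at 12.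

Step 9. Chlorination may not stop at the sulfide, or HCl may strip the MOM ethers, so that the leaving group cannot be installed cleanly. The fallback sets out from 13 and gives up the leaving group in favour of a later oxidation. Ketal Claisen rearrangement with 19 under the conditions of step 11 should proceed through the mixed ketal F8 and the allyl vinyl ether F9 to the α-methylene diketone F10. IBX (DMSO/PhF, 70 °C) should then dehydrogenate the only enolisable ketone across C4–C4a to oxatriene 23, which electrocyclises; the fallback comes back to the route at 24.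

Further compounds
F1 | step 11 | (1R,6R)-6-hydroxy-4-(hydroxymethyl)-6-methyl-5-oxo-3-(phenylsulfonyl)cyclohex-3-en-1-yl 2-methoxy-3,4-bis(methoxymethoxy)-6-methylbenzoate | COc1c(OCOC)c(OCOC)cc(C)c1C(=O)O[C@@H]1CC(S(=O)(=O)c2ccccc2)=C(CO)C(=O)[C@]1(C)O
F2 | step 11 | mixed methyl ketal of 19 on the primary hydroxyl of F1 (ketal carbon epimers) | COc1c(OCOC)c(OCOC)cc(C)c1C(=O)O[C@@H]1CC(S(=O)(=O)c2ccccc2)=C(COC(C)(OC)/C=C/C(=O)OC(C)(C)C)C(=O)[C@]1(C)O
F3 | step 11 | tert-butyl (2E)-4-alkoxypenta-2,4-dienoate in which the alkoxy group is the C4 oxymethyl of F1 | COc1c(OCOC)c(OCOC)cc(C)c1C(=O)O[C@@H]1CC(S(=O)(=O)c2ccccc2)=C(COC(=C)/C=C/C(=O)OC(C)(C)C)C(=O)[C@]1(C)O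
F4 | step 2 | (R)-5-hydroxy-2-methylcyclohex-2-en-1-one | CC1=CC[C@H](CC1=O)O
F5 | step 2 | (R)-5-[(tert-butyldimethylsilyl)oxy]-2-methylcyclohex-2-en-1-one | CC1=CC[C@H](CC1=O)O[Si](C)(C)C(C)(C)C
F6 | step 2 | (2R,3R,5R)-5-[(tert-butyldimethylsilyl)oxy]-2,3-dihydroxy-2-methylcyclohexan-1-one | O[C@@H]1C[C@@H](O[Si](C)(C)C(C)(C)C)CC(=O)[C@]1(C)O
F7 | step 2 | (1R,2R,5R)-5-[(tert-butyldimethylsilyl)oxy]-2-hydroxy-2-methyl-3-oxocyclohexyl 2-methoxy-3,4-bis(methoxymethoxy)-6-methylbenzoate | COc1c(OCOC)c(OCOC)cc(C)c1C(=O)O[C@@H]1C[C@@H](O[Si](C)(C)C(C)(C)C)CC(=O)[C@]1(C)O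
F8 | step 9 | mixed methyl ketal of 19 on the primary hydroxyl of 13 (ketal carbon epimers) | COc1c(OCOC)c(OCOC)cc(C)c1C(=O)O[C@@H]1CC=C(COC(C)(OC)/C=C/C(=O)OC(C)(C)C)C(=O)[C@]1(C)O
F9 | step 9 | tert-butyl (2E)-4-alkoxypenta-2,4-dienoate in which the alkoxy group is the C4 oxymethyl of 13 | COc1c(OCOC)c(OCOC)cc(C)c1C(=O)O[C@@H]1CC=C(COC(=C)/C=C/C(=O)OC(C)(C)C)C(=O)[C@]1(C)O
F10 | step 9 | tert-butyl (2E)-5-[(4R,5R)-5-(ArCO2)-4-hydroxy-4-methyl-2-methylidene-3-oxocyclohexyl]-4-oxopent-2-enoate (C1 epimers) | COc1c(OCOC)c(OCOC)cc(C)c1C(=O)O[C@@H]1CC(CC(=O)/C=C/C(=O)OC(C)(C)C)C(=C)C(=O)[C@]1(C)O
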